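The route rests on cutting the exocyclic CH2–CH2 bond of the side chain. The key step exploits the 1,3-dioxygenated unit formed by the tertiary carbinol carbon C1 of the cyclohexanone ring, the two side-chain CH2 groups and the ester oxygen: it is read as a carbo-oxygenated exocyclic alkene. In one three-component operation a palmitoyloxymethyl radical adds to the =CH2 carbon of 4-methylidenecyclohexanone, the tertiary ring radical is oxidised to the cation, the palmitate carbonyl traps it as a six-membered acyloxonium ion and water releases the tertiary alcohol. The precursors are iodomethyl palmitate, made in two steps from palmitic acid, and the unprotected methylidene ketone.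

Key step: step 3

Remark: 4-methylidenecyclohexanone (4) is taken as a purchasable building block. The target is achiral (the carbinol carbon lies on the mirror plane of the ring), so no stereocentre has to be set.

Step 1
Reactants: 1 palmitic acid
Product: 2 chloromethyl palmitate
Conditions: ClCH2OSO2Cl (1.2 equiv), NaHCO3 (4 equiv), Bu4NHSO4 (0.1 equiv), CH2Cl2/H2O, 0 °C to rt
Reagents that add atoms: chloromethyl chlorosulfate, ClCOS(=O)(=O)Cl
Why: Phase-transfer O-alkylation of the carboxylate, an SN2 displacement at CH2 in which chlorosulfate leaves far more readily than chloride, so the chloromethyl ester should be retained.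

Step 2
Reactants: 2 chloromethyl palmitate
Product: 3 iodomethyl palmitate
Conditions: NaI (2 equiv), acetone, rt, dark; filtration, Na2S2O3 wash, used without chromatography
Reagents that add atoms: sodium iodide, [Na+].[I-]
Why: Finkelstein halide exchange at an α-acyloxy CH2 that is activated for SN2, driven by precipitation of NaCl from acetone.

Step 3
Reactants: 3 iodomethyl palmitate; 4 4-methylidenecyclohexanone (3 equiv)
Product: 6 2-(1-hydroxy-4-oxocyclohexyl)ethyl palmitate, via spiro-1,3-dioxan-2-ylium iodide 5 (not isolated)
Conditions: fac-Ir(ppy)3 (1 mol%), NaHCO3 (2 equiv), acetone/H2O 9:1, degassed, blue LEDs (450 nm), rt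
Reagents that add atoms: water, O
Why: Proposed new method: excited fac-Ir(ppy)3 should reduce the C–I bond of 3 to the palmitoyloxymethyl radical, which adds to the unsubstituted =CH2 carbon of 4 (forming the CH2–CH2 bond), and the resulting tertiary ring radical is oxidised by Ir(IV) to the cation, closing a redox-neutral radical-polar crossover. The cation is expected to be trapped by the ester carbonyl oxygen, 1,5 to it, as the spiro 1,3-dioxan-2-ylium ion 5, which water opens at C2 to an orthoacid that collapses to the primary ester/tertiary alcohol 6 while NaHCO3 takes up HI. The closest known reaction types are the photoredox three-component oxyalkylation of styrenes with alkyl halides and water, and the tin-free addition of acyloxymethyl radicals from iodomethyl esters to C=C and C=N acceptors; new here is their union on an unactivated 1,1-dialkylethylene with an α-acyloxy radical. The only ring closed is the transient six-membered acyloxonium ring (carbonyl oxygen onto the cation, 1,3-acyloxy participation, the C=O lying inside the new ring), and it is opened again in the same flask, so no ring of 6 is formed here. No stereocentre arises, since the carbinol carbon lies on the mirror plane of the ring. The step needs addition at CH2 and not at the ring carbon, secured by the 1,1-disubstitution (unhindered terminus, tertiary radical), and C–O capture in preference to E1 proton loss, secured by the intramolecular carbonyl trap, the primary ester being the thermodynamic outcome of orthoacid opening.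

Compound list
1 | palmitic acid (hexadecanoic acid) | CCCCCCCCCCCCCCCC(=O)O | starting material
2 | chloromethyl palmitate (chloromethyl hexadecanoate) | CCCCCCCCCCCCCCCC(=O)OCCl | intermediate
3 | iodomethyl palmitate (iodomethyl hexadecanoate) | CCCCCCCCCCCCCCCC(=O)OCI | intermediate
4 | 4-methylidenecyclohexan-1-one | C=C1CCC(=O)CC1 | starting material
5 | 9-oxo-2-pentadecyl-1,3-dioxaspiro[5.5]undecan-2-ylium iodide (spiro acyloxonium ion, O1 on the spiro carbon) | CCCCCCCCCCCCCCCC1=[O+]CCC2(CCC(=O)CC2)O1.[I-] | intermediate
6 | 2-(1-hydroxy-4-oxocyclohexyl)ethyl palmitate (achiral) | CCCCCCCCCCCCCCCC(=O)OCCC1(O)CCC(=O)CC1 | target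

Total step count: 3
Longest linear sequence: 3 steps (1 → 2 → 3 → 6)

Steps most likely to fail

Step 3 (new method). The weakly nucleophilic palmitoyloxymethyl radical may be reduced or its iodide precursor hydrolysed faster than addition to the electron-neutral alkene occurs. The tertiary cation may also lose a ring proton before it is trapped, or orthoacid opening may leave the acyl group on the tertiary oxygen. The fallback uses known chemistry, sets out from 4, returns at 6 and still makes the same CH2–CH2 bond. Compound 4 is ketalised with ethylene glycol (PPTS, benzene, Dean–Stark) to 8-methylidene-1,4-dioxaspiro[4.5]decane F1. A Me2AlCl-promoted carbonyl-ene reaction with paraformaldehyde (CH2Cl2, −78 to 0 °C) should join the formaldehyde carbon to the =CH2 carbon and give the homoallylic alcohol 2-(1,4-dioxaspiro[4.5]dec-7-en-8-yl)ethanol F2. Steglich esterification with 1 (EDC, DMAP, CH2Cl2) gives 2-(1,4-dioxaspiro[4.5]dec-7-en-8-yl)ethyl palmitate F3. Mukaiyama hydration (Co(acac)2, PhSiH3, O2, THF) should place the hydroxyl on the more substituted ring carbon and give 2-(8-hydroxy-1,4-dioxaspiro[4.5]decan-8-yl)ethyl palmitate F4. PPTS in wet acetone then removes the ketal and delivers 6.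

Step 2. The iodomethyl ester may decompose under light and moisture during isolation, or the exchange may stall. The fallback replaces the halide by a bench-stable redox-active ester as radical precursor; it sets out from 1 and returns at 6. Compound 1 is O-alkylated with tert-butyl bromoacetate (K2CO3, DMF) to tert-butyl 2-(palmitoyloxy)acetate F5. TFA in CH2Cl2 frees 2-(palmitoyloxy)acetic acid F6. N-Hydroxyphthalimide, DIC and catalytic DMAP give 1,3-dioxoisoindolin-2-yl 2-(palmitoyloxy)acetate F7. Under the photocatalyst of step 3, F7 should lose CO2 and phthalimide to give the same palmitoyloxymethyl radical, which is carried on with 4 and water to 6.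

Step 1. The soap-like carboxylate may emulsify the two-phase system, and the chloromethyl ester may be alkylated a second time by palmitate to the methylene diester. The fallback changes from carboxylate alkylation to formaldehyde insertion into an acyl chloride; it sets out from 1 and returns at 2. Compound 1 is converted to palmitoyl chloride F8 ((COCl)2, cat. DMF, CH2Cl2). F8 is then heated with paraformaldehyde and catalytic ZnCl2 (neat, 80 °C), so that formaldehyde inserts into the C–Cl bond to give 2.

Further compounds
F1 | step 3 | 8-methylidene-1,4-dioxaspiro[4.5]decane | C=C1CCC2(CC1)OCCO2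
F2 | step 3 | 2-(1,4-dioxaspiro[4.5]dec-7-en-8-yl)ethan-1-ol | OCCC1=CCC2(CC1)OCCO2
F3 | step 3 | 2-(1,4-dioxaspiro[4.5]dec-7-en-8-yl)ethyl palmitate | CCCCCCCCCCCCCCCC(=O)OCCC1=CCC2(CC1)OCCO2
F4 | step 3 | 2-(8-hydroxy-1,4-dioxaspiro[4.5]decan-8-yl)ethyl palmitate | CCCCCCCCCCCCCCCC(=O)OCCC1(O)CCC2(CC1)OCCO2
F5 | step 2 | tert-butyl 2-(palmitoyloxy)acetate | CCCCCCCCCCCCCCCC(=O)OCC(=O)OC(C)(C)C
F6 | step 2 | 2-(palmitoyloxy)acetic acid | CCCCCCCCCCCCCCCC(=O)OCC(=O)O
F7 | step 2 | 1,3-dioxoisoindolin-2-yl 2-(palmitoyloxy)acetate | CCCCCCCCCCCCCCCC(=O)OCC(=O)ON1C(=O)c2ccccc2C1=O
F8 | step 1 | palmitoyl chloride (hexadecanoyl chloride) | CCCCCCCCCCCCCCCC(=O)Cl
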